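(All runs come from a simulation on assumed constants; noise was put on by code.)

What struck me first was the slowness of the blue run: from 0.36 M of solid Z it had 39 % of J at 4.00 h, less than the 69 % the amber run had at that time from 0.027 M.

| setting | amber | blue | Wednesday's | Thursday's | Tuesday's | Friday's | Monday's |
|---|---|---|---|---|---|---|---|
| Z | 0.027 M | 0.36 M | 0.030 M | 0.30 M | 0.11 M | 0.20 M | 0.40 M |
| remark | run made earlier | run made earlier |  |  |  |  |  |
| time |  |  | 4.0 h | 4.0 h | 4.0 h | 4.0 h | 4.0 h |

- amber (time / h: J / %): 0.333: 24; 0.667: 42; 1.00: 49; 2.00: 63; 4.00: 69
- blue (time / h: J / %): 0.333: 3; 0.667: 8; 1.00: 11; 2.00: 20; 4.00: 39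

(each reading ± 1.5 percentage points)

- in percentages every species weighs as the Z in it: one J counts as two
- in percentages every species weighs as the Z in it: one E counts as three
- as a solid, counted per litre of solution: Z
- the earlier runs were read with a standard deviation of 1.5 percentage points
- steps thought possible: 2 D -> J; Z <-> D; D + J -> E
- at the start none of Z is in solution
- what has only dissolved of Z counts as not reacted

* all flasks from highest to lowest amount of J, in percent of the Z charged, at 4.0 h (Wednesday's / Thursday's / Tuesday's / Friday's / Monday's)
* the amount of J, in percent of the Z charged of the flask you put first, at 4.0 h
* the amount of J, in percent of the Z charged of the flask you put last, at 4.0 h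

I built the flask up one step at a time. With the main step by itself, two D going to J from a charge in solution, the rate goes with the square of the concentration, so a larger charge should convert faster in percent. The blue run went the other way, which refuted that picture.

Then I added the dissolving of Z. I supposed that while solid stands, the solution holds about the same D whatever the charge, so that J grows at about one molar rate, zero-order in the charge; the blue readings of 11 %, 20 % and 39 % at 1.00 h, 2.00 h and 4.00 h do rise nearly in a line. So I read from the blue run the allowance A = 0.140 M, the J, counted as the Z in it, that I expected by that time in a flask still holding solid then. Equal J in each flask was the zero of my scale, and percent then falls as one over the charge. That gave me 35.1 % for Monday's and 46.8 % for Thursday's, each carrying the scatter of the reading.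

Last I added D + J to E, which eats product. The net reading A already holds that loss, but small charges needed a roof, and the amber run gained just 6 percentage points between 2.00 h and 4.00 h. I took its reading of 69 % as a rough roof, not a bound, and the lesser of A over charge and roof as my number. The two meet at 0.203 M, so I put Friday's, at 0.20 M, a little below both, and could not separate Tuesday's from Wednesday's.

The forecast gave Tuesday's > Wednesday's > Friday's > Thursday's > Monday's, with 72 % (range 67 % to 77 %) on top and 35 % (range 32 % to 38 %) at the bottom, and it said “Tuesday and Wednesday are close.”

The flasks gave Wednesday's > Tuesday's > Friday's > Thursday's > Monday's, with 71.3 % on top and 35.0 % at the bottom: both values lay within the forecast's ranges, but Wednesday's took first place.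

    2 D → J (k = 0.00630 /M/s)
    Z ⇌ D, rate k2*(cs2 - [D]) while solid is left; crystals form when [D] > cs2 (solubility = 40.0 mM, k = 0.00220 /s)
    D + J → E (k = 0.00140 /M/s)

A over the charge gave 35.1 % for Monday's against 35.0 % found, and 46.8 % for Thursday's against 46.7 %; at 4.0 h solid Z still stood at 38.1 % and 17.4 % of their charges. The main reason Monday's stood so low is the low solubility of D, which also sets how fast it dissolves: with it taken away, Monday's rises from 35.0 % to 67.8 %. For the neighbour of Monday's with 0.16 M of Z, A gives 87.5 %, above the roof, so I read 69 %; it came to 64.9 %, with solid Z at 0 %.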